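## The problem

The target is a linear octamer of eight benzene rings, lettered A to H from the 2,4,6-trihydroxyphenyl end, joined only by seven diaryl ether oxygens and carrying twenty-one free phenolic hydroxyls. It has no stereocentre and its diaryl ethers rotate freely, so there is nothing to control stereochemically and no centre that could steer another. The difficulty lies in how the rings are joined. Rings B, D and F are 1,4-phenylene units whose C4 ether oxygen sits between two hydroxyls (C3 and C5). Rings C, E and G are pentaoxygenated, with two adjacent ether oxygens at C1 and C6 followed by hydroxyls at C5, C4 and C3. Ring H is a 3,4,5-trihydroxyphenyl ether. Every ether oxygen therefore sits on at least one doubly ortho-substituted, electron-rich carbon, the least favourable case both for copper-mediated couplings and for addition–elimination. The ring A ether is the most crowded: C1 of ring A lies between the C2 and C6 hydroxyls, and the ring has no free position for an activating group. The free polyphenol is oxidised easily, above all under base, so the hydroxyls must stay masked until the last step, and that step must break alkyl–oxygen bonds without touching aryl–oxygen–aryl bonds. The enabling feature is ring A itself: its hydroxyl-bearing carbons C2, C4 and C6 correspond to the C1, C3 and C5 carbonyls of a 3,5-dioxohexanoate, and its ether-bearing C1 to the C6 methylene of that chain. The crowded aryl ether can thus be made first as an unhindered alkyl aryl ether, and ring A closed around it by one carbon–carbon bond.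

## Retrosynthesis

**Target 26 to octamer triol 25.** The eighteen O–methyl bonds of rings B to H are cut. Methyl ethers are preferred to benzyl or silyl groups because the commercial aromatics already carry them and because they survive organolithium, copper, palladium, peracid and methoxide chemistry. Ring A is left free in 25, since it is formed free and never needs protection. The forward step must cleave eighteen alkyl–oxygen bonds exhaustively while leaving seven diaryl ethers intact and the product unoxidised.

**Triol 25 to triketide 23.** The bond between C1 of ring A (the ether carbon) and the neighbouring hydroxyl-bearing carbon is cut, through trione 24. The neighbouring cut, at the ring A–oxygen–ring B ether, would demand arylation of a 2,4,6-trioxygenated phenol at its most hindered oxygen. An aldol-type opening of ring A would lead to a resorcinol pattern, not the 1,3,5-pattern needed. The precursor 23 has one ring fewer, and the difficult ether has become a primary alkyl aryl ether. The forward reaction must acylate at carbon (C6 onto the C1 ester) in preference to oxygen.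

**Triketide 23 to ester 20 and methyl acetoacetate 21; ester 20 to phenol 18 and methyl bromoacetate 19.** The C4–C5 bond of the chain is cut to the ester 20 and the dianion 22 of 21. The O–CH2 bond is then cut to 18 and 19. Both fragments are simple and both bond formations are classical. This is the point where the ring A ether oxygen is attached, by substitution at a primary carbon. The acylation must outrun enolisation of 20.

**Heptamer phenol 18 back to block phenol 7 and boronic acid 8.** The hydroxyl of 18 is traced to the bromine of 17. The three ethers from C6 of rings C, E and G to C1 of rings D, F and H are then cut one after another: 17 to boronic acid 16 plus 7, 16 to bromide 13, 13 to boronic acid 12 plus 7, 12 to bromide 9, and 9 to 7 plus 8. In each cut the oxygen stays on the crowded carbon as a phenol and the partner is an arylboron with two free ortho positions, the polarity that an oxidative copper coupling tolerates. This is preferred to a halide-based coupling because the oxidative coupling leaves an aryl bromide untouched. One two-ring block, 7, can therefore bring in its own handle for the next round and serve three times. The heptamer is reduced to one block and one commercial boronic acid. The forward couplings must spare the bromine and must not oxidise the electron-rich phenol.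

**Block phenol 7 to fluoroaldehyde 3 and bromophenol 4; 3 to fluoroarene 1.** The remaining ether type, from C4 of a 2,6-dimethoxyphenyl ring to C1 of a pentaoxygenated ring, has substituents ortho to both ends. It is cut so that the crowded oxygen is again the nucleophile (4). The carbon electrophile (3) carries a formyl group ortho to fluoride: this activates the displacement and is afterwards converted, through formate 6, into the C6 hydroxyl of 7. No metal is involved, so the bromine of 4 is not at risk. Aldehyde 3 comes from 1 through aryllithium 2; the two ring hydrogens of 1 are equivalent, so only one product is possible.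

## Roads not taken

**Alternative 1:** The cut runs through both ether bonds of ring G. In the forward sense the cationic [CpRu]+ complex of 1,2-dichloro-3,4,5-trimethoxybenzene, as its hexafluorophosphate A2, would be attacked first by the hexameric phenol A3 (rings A to F as methyl ethers, hydroxyl at C4 of ring F) and then by 3,4,5-trimethoxyphenol A4. This gives the ruthenium-bound permethylated octamer A1; release of the metal and cleavage of twenty-one methyl ethers would follow.
- Merits: the metal turns the most electron-rich ring into a strong electrophile, so even doubly ortho-substituted phenoxides should add near room temperature. Two of the hardest ethers are made in one flask, and the union is convergent. As an ether-forming event it is probably more reliable than steps 2, 6 and 8 of the chosen route.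
- Weak points: the constitution depends on the order of attack. A3 must take the chloride next to the ring hydrogen and A4 the one next to the methoxy group, and only a steric bias separates the two; a regioisomeric octamer could hardly be removed. Ruthenium is used stoichiometrically on a late intermediate and must be released from a molecule with seven other arenes able to bind it. A3 itself contains five ethers of the same difficult kinds, including the ring A ether, for which this plan offers nothing.
- Comparison: the chosen plan cannot match the mildness and convergence of this union. Against that it sets constitutional certainty at every ether, no stoichiometric precious metal, and a solution for ring A.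

**Alternative 2:** The cut is the C2–C3 bond of ring E, which traces the whole ring to a four-membered precursor. Heating the racemic cyclobutenone A6, whose 1-aryloxyvinyl group carries the ring A to D tetramer through the ring D oxygen, would open it to a dienylketene. Electrocyclisation and tautomerisation then give the pentamer A5, with a free hydroxyl at C3 and a methoxymethyl ether at C6 of ring E.
- Merits: the crowded bond from the ring D oxygen to C1 of ring E is never formed as a diaryl ether, since it enters as a vinyl ether. The pericyclic sequence fixes the substitution pattern, and the ring E oxygens arrive differentiated. A thermal, reagent-free step of this kind is more predictable than the Claisen closure of step 12.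
- Weak points: the vinyl ether must be metalated at its alpha carbon in a tetramer full of methoxy groups that direct ring metalation. The tetramer, with the ring A and ring C ethers, must exist beforehand. Only ring E profits, although rings C and G have the same pattern. After the key step three ethers remain to be made, the first at the crowded C6 oxygen.
- Comparison: both plans replace a crowded ether by the construction of a ring. Alternative 2 applies the idea to a ring type that occurs three times, where each repetition costs several steps. The chosen plan applies it once, to ring A, where the conventional ether is worst and the detour costs three steps (10 to 12). The price is a less certain ring closure, for which a fallback from 17 is held ready.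

**Alternative 3:** The cut is at the four aryl C4–oxygen bonds of rings C, E, G and H, traced back to formyl groups. A peracid would convert the tetra-aldehyde A8 into four aryl formates, and methanolysis would give the tetraphenol A7, to be methylated or taken directly to global ether cleavage.
- Merits: each formyl group would first have activated the para position, C1 of its ring, for fluoride displacement by a crowded phenoxide, and all four then become oxygens in one operation. This is more convergent than anything in the chosen route and, at the ether-forming stage, no less sound than step 2.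
- Weak points: four oxidations must all go to completion on one molecule, and partly oxidised octamers would be nearly inseparable. A7 contains four 2,6-dimethoxyphenols, among the most easily oxidised phenols, which meet the peracid as they form. The activation reaches only C1 of those rings; the ethers at C6 of rings C, E and G and the ring A ether still need copper chemistry at crowded positions, now with free aldehydes present.
- Comparison: the chosen route uses the same pairing of formyl-activated displacement and Baeyer–Villiger oxidation (steps 2 and 3), but once, on a two-ring compound that can be purified and is then used three times. It gives up the one-step unmasking of four oxygens and gains an oxidation that never has to be complete on the octamer, and a ring A ether that needs no coupling.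

Key step: step 12

Remark: fluoroarene 1 is taken to be a catalogue compound, and the target, having no stereocentre and freely rotating diaryl ethers, is treated as a single achiral compound.

## Route

Step 1
Reactants: 1 5-fluoro-1,2,3-trimethoxybenzene
Product: 3 6-fluoro-2,3,4-trimethoxybenzaldehyde, via aryllithium 2 (not isolated)
Conditions: n-BuLi, THF, −78 °C; DMF, −78 °C to 0 °C; aq. NH4Cl
Reagents that add atoms: N,N-dimethylformamide, CN(C)C=O
Why: Directed ortho-metalation: the only two ring hydrogens of 1 are equivalent and each lies between fluorine and a methoxy group, both of which acidify and direct; at −78 °C aryllithium 2 should not lose LiF, and formylation with DMF can give only one isomer.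

Step 2
Reactants: 3 6-fluoro-2,3,4-trimethoxybenzaldehyde; 4 4-bromo-2,6-dimethoxyphenol
Product: 5 6-(4-bromo-2,6-dimethoxyphenoxy)-2,3,4-trimethoxybenzaldehyde
Conditions: Cs2CO3, DMSO, 100 °C, N2
Reagents that add atoms: none
Why: Nucleophilic aromatic substitution by addition–elimination: the fluoride of 3 is ortho to the formyl group, which takes up the charge of the Meisenheimer intermediate, and the cesium phenoxide of 4 is reactive in DMSO despite its two flanking methoxyls. No metal is present, so the aryl bromide of 4 should pass through untouched.

Step 3
Reactants: 5 6-(4-bromo-2,6-dimethoxyphenoxy)-2,3,4-trimethoxybenzaldehyde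
Product: 7 6-(4-bromo-2,6-dimethoxyphenoxy)-2,3,4-trimethoxyphenol (block phenol), via aryl formate 6 (not isolated)
Conditions: mCPBA, CH2Cl2, 0 °C to rt; aq. Na2S2O3 wash; K2CO3, MeOH, rt
Reagents that add atoms: 3-chloroperbenzoic acid (mCPBA), OOC(=O)c1cccc(Cl)c1
Why: Baeyer–Villiger oxidation in its Dakin-type form: the aryl group of 5, with oxygen donors ortho, ortho and para to the formyl carbon, migrates in preference to hydrogen to give formate 6, which carbonate in methanol cleaves. The peracid is destroyed before the phenol is set free, so the electron-rich 7 should escape over-oxidation.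

Step 4
Reactants: 7 6-(4-bromo-2,6-dimethoxyphenoxy)-2,3,4-trimethoxyphenol; 8 (3,4,5-trimethoxyphenyl)boronic acid
Product: 9 5-bromo-1,3-dimethoxy-2-[3,4,5-trimethoxy-2-(3,4,5-trimethoxyphenoxy)phenoxy]benzene (trimer bromide; rings F–G–H)
Conditions: 8 (2 equiv), Cu(OAc)2 (1 equiv), pyridine, 4 Å molecular sieves, CH2Cl2, dry air, rt
Reagents that add atoms: none
Why: Chan–Lam coupling: transmetalation of 8 to copper, binding of the phenoxide of 7 and C–O reductive elimination from trivalent copper at room temperature; the reaction accepts doubly ortho-substituted phenols when the arylboron partner is unhindered, as 8 is. The aryl bromide is inert under these oxidative conditions and is kept as the handle for step 5.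

Step 5
Reactants: 9 trimer bromide
Product: 12 {3,5-dimethoxy-4-[3,4,5-trimethoxy-2-(3,4,5-trimethoxyphenoxy)phenoxy]phenyl}boronic acid (trimer boronic acid), via trimer aryllithium 10 (not isolated), via trimer triisopropoxyborate 11 (not isolated)
Conditions: n-BuLi, THF, −78 °C; B(OiPr)3, −78 °C to rt; 1 M HCl
Reagents that add atoms: triisopropyl borate, CC(C)OB(OC(C)C)OC(C)C; water, O
Why: Bromine–lithium exchange is faster at −78 °C than any ring deprotonation, and trapping of 10 with the borate gives ate complex 11, which acid hydrolyses to boronic acid 12. Compound 9 carries only ethers, which tolerate the organolithium.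

Step 6
Reactants: 12 trimer boronic acid; 7 block phenol
Product: 13 pentamer bromide (rings D to H as permethyl ethers; bromine at C1 of ring D)
Conditions: 7 (2 equiv), Cu(OAc)2 (1 equiv), pyridine, 4 Å molecular sieves, CH2Cl2, dry air, rt
Reagents that add atoms: none
Why: Chan–Lam coupling as in step 4, now with the block phenol 7 in excess and the unhindered boronic acid 12 as the limiting partner; the new ether joins C6 of ring E to C1 of ring F. The bromine of 7 survives and becomes the handle of the next round.

Step 7
Reactants: 13 pentamer bromide
Product: 16 pentamer boronic acid (rings D to H; B(OH)2 at C1 of ring D), via pentamer aryllithium 14 (not isolated), via pentamer triisopropoxyborate 15 (not isolated)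
Conditions: n-BuLi, THF, −78 °C; B(OiPr)3, −78 °C to rt; 1 M HCl
Reagents that add atoms: triisopropyl borate, CC(C)OB(OC(C)C)OC(C)C; water, O
Why: The same bromine–lithium exchange and borylation as in step 5, through 14 and 15; the additional rings carry only methyl and diaryl ethers.

Step 8
Reactants: 16 pentamer boronic acid; 7 block phenol
Product: 17 heptamer bromide (rings B to H as permethyl ethers; bromine at C1 of ring B)
Conditions: 7 (2 equiv), Cu(OAc)2 (1 equiv), pyridine, 4 Å molecular sieves, CH2Cl2, dry air, rt
Reagents that add atoms: none
Why: Third Chan–Lam coupling, joining C6 of ring C to C1 of ring D and completing the ring B to H chain. The retained bromine now sits on C1 of ring B, where the last oxygen is needed.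

Step 9
Reactants: 17 heptamer bromide
Product: 18 heptamer phenol (rings B to H as permethyl ethers; hydroxyl at C1 of ring B)
Conditions: Pd2(dba)3 (2 mol %), tBuXPhos (8 mol %), KOH, 1,4-dioxane–H2O, 100 °C; then 1 M HCl
Reagents that add atoms: potassium hydroxide, [K+].[OH-]
Why: Palladium-catalysed hydroxylation of an aryl bromide: oxidative addition to zerovalent palladium, exchange of bromide for hydroxide and C–O reductive elimination driven by the bulky biaryl phosphine. The bromide is unhindered, and the methyl and diaryl ethers are inert to hot hydroxide.

Step 10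
Reactants: 18 heptamer phenol; 19 methyl bromoacetate
Product: 20 methyl 2-(heptamer-oxy)acetate (ring B C1–O–CH2–CO2Me)
Conditions: K2CO3, acetone, 56 °C
Reagents that add atoms: none
Why: Williamson ether synthesis: the phenoxide of 18, flanked only by hydrogens, displaces bromide from the primary carbon of 19 by SN2. This forms the future ring A ether bond while its carbon is still unhindered.

Step 11
Reactants: 20 methyl 2-(heptamer-oxy)acetate; 21 methyl acetoacetate
Product: 23 methyl 6-(heptamer-oxy)-3,5-dioxohexanoate (triketide), via methyl acetoacetate dianion 22 (not isolated)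
Conditions: 21 (3 equiv), NaH, THF, 0 °C; n-BuLi, 0 °C; 20, −78 °C to 0 °C; 1 M HCl
Reagents that add atoms: none
Why: Claisen-type gamma-acylation of a beta-keto ester dianion: the terminal carbanion of 22 adds to the ester of 20, which the alpha-aryloxy group makes more electrophilic, and methoxide is lost. Excess dianion is used because the product is deprotonated as it forms, which also shields it from further attack.

Step 12
Reactants: 23 methyl 6-(heptamer-oxy)-3,5-dioxohexanoate
Product: 25 octamer triol (ring A a free 2,4,6-trihydroxyphenyl ether; rings B to H as permethyl ethers), via 2-(heptamer-oxy)cyclohexane-1,3,5-trione 24 (not isolated)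
Conditions: NaOMe (6 equiv), MeOH–THF, 65 °C, Ar; 1 M HCl, 0 °C
Reagents that add atoms: none
Why: Methoxide converts 23 into its C4 enolate and, in equilibrium, into the bis-enolate also deprotonated at C6, the methylene acidified by the C5 carbonyl and the aryloxy oxygen; in this species the ester carbonyl is not part of an enolate and stays electrophilic. The C6 carbon of the C5–C6 enolate attacks the C1 ester carbonyl in a 6-(enolendo)-exo-trig closure, the favoured mode for this ring size, and loss of methoxide gives trione 24, whose enolisation to the phloroglucinolate of 25 is irreversible and pulls the preceding equilibria forward. The closest known reaction type is the base-mediated Claisen cyclisation of 3,5-dioxohexanoate esters, and of 4-hydroxy-6-methyl-2-pyranone after methanolysis, to phloroglucinol, the laboratory counterpart of the enzymatic folding of a triketide. No stereocentre is formed, since the one sp3 carbon of 24 that bears the aryloxy group becomes aromatic. The selectivity needed is acylation at carbon over oxygen: attack by the C5 enol oxygen would give a 4-hydroxy-2-pyranone, but that lactone can be reopened by methoxide whereas the aromatic product cannot, and the aryloxy group raises the share of the C6 carbanion. Regiochemistry is not in question, because C6 is the only carbanion that can reach the ester through a six-membered ring, and aldol closures would need four-membered rings. The methyl and diaryl ethers of rings B to H are inert to methoxide, and exclusion of oxygen protects the electron-rich triol until acidification.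

Step 13
Reactants: 25 octamer triol
Product: 26 CNP0206369.0 (target; all twenty-one hydroxyls free)
Conditions: BBr3 (excess), CH2Cl2, −78 °C to rt, Ar; MeOH then H2O, degassed
Reagents that add atoms: none
Why: Lewis acid cleavage of aryl methyl ethers: each methoxy oxygen binds boron and bromide attacks the methyl carbon by SN2, a path closed to the diaryl ether oxygens, so the seven aryl–O–aryl bonds should survive. Ring A is already free and only consumes reagent; work-up and isolation are kept acidic and oxygen-free.

## Compound list

1 | 5-fluoro-1,2,3-trimethoxybenzene | COc1cc(F)cc(OC)c1OC | starting material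
2 | (6-fluoro-2,3,4-trimethoxyphenyl)lithium | [Li]c1c(F)cc(OC)c(OC)c1OC | intermediate (not isolated)
3 | 6-fluoro-2,3,4-trimethoxybenzaldehyde | O=Cc1c(F)cc(OC)c(OC)c1OC | intermediate
4 | 4-bromo-2,6-dimethoxyphenol | COc1cc(Br)cc(OC)c1O | starting material
5 | 6-(4-bromo-2,6-dimethoxyphenoxy)-2,3,4-trimethoxybenzaldehyde | O=Cc1c(Oc2c(OC)cc(Br)cc2OC)cc(OC)c(OC)c1OC | intermediate
6 | 6-(4-bromo-2,6-dimethoxyphenoxy)-2,3,4-trimethoxyphenyl formate | O=COc1c(Oc2c(OC)cc(Br)cc2OC)cc(OC)c(OC)c1OC | intermediate (not isolated)
7 | 6-(4-bromo-2,6-dimethoxyphenoxy)-2,3,4-trimethoxyphenol (block phenol) | Oc1c(Oc2c(OC)cc(Br)cc2OC)cc(OC)c(OC)c1OC | intermediate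
8 | (3,4,5-trimethoxyphenyl)boronic acid | COc1cc(B(O)O)cc(OC)c1OC | starting material
9 | 5-bromo-1,3-dimethoxy-2-[3,4,5-trimethoxy-2-(3,4,5-trimethoxyphenoxy)phenoxy]benzene (trimer bromide, rings F–G–H) | Brc1cc(OC)c(Oc2cc(OC)c(OC)c(OC)c2Oc2cc(OC)c(OC)c(OC)c2)c(OC)c1 | intermediate
10 | trimer aryllithium (lithium in place of the bromine of 9) | [Li]c1cc(OC)c(Oc2cc(OC)c(OC)c(OC)c2Oc2cc(OC)c(OC)c(OC)c2)c(OC)c1 | intermediate (not isolated)
11 | lithium triisopropoxy(trimer-aryl)borate | [Li+].CC(C)O[B-](OC(C)C)(OC(C)C)c1cc(OC)c(Oc2cc(OC)c(OC)c(OC)c2Oc2cc(OC)c(OC)c(OC)c2)c(OC)c1 | intermediate (not isolated)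
12 | {3,5-dimethoxy-4-[3,4,5-trimethoxy-2-(3,4,5-trimethoxyphenoxy)phenoxy]phenyl}boronic acid (trimer boronic acid) | OB(O)c1cc(OC)c(Oc2cc(OC)c(OC)c(OC)c2Oc2cc(OC)c(OC)c(OC)c2)c(OC)c1 | intermediate
13 | 5-bromo-2-(2-{3,5-dimethoxy-4-[3,4,5-trimethoxy-2-(3,4,5-trimethoxyphenoxy)phenoxy]phenoxy}-3,4,5-trimethoxyphenoxy)-1,3-dimethoxybenzene (pentamer bromide, rings D to H) | Brc1cc(OC)c(Oc2cc(OC)c(OC)c(OC)c2Oc2cc(OC)c(Oc3cc(OC)c(OC)c(OC)c3Oc3cc(OC)c(OC)c(OC)c3)c(OC)c2)c(OC)c1 | intermediate
14 | pentamer aryllithium (lithium in place of the bromine of 13) | [Li]c1cc(OC)c(Oc2cc(OC)c(OC)c(OC)c2Oc2cc(OC)c(Oc3cc(OC)c(OC)c(OC)c3Oc3cc(OC)c(OC)c(OC)c3)c(OC)c2)c(OC)c1 | intermediate (not isolated)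
15 | lithium triisopropoxy(pentamer-aryl)borate | [Li+].CC(C)O[B-](OC(C)C)(OC(C)C)c1cc(OC)c(Oc2cc(OC)c(OC)c(OC)c2Oc2cc(OC)c(Oc3cc(OC)c(OC)c(OC)c3Oc3cc(OC)c(OC)c(OC)c3)c(OC)c2)c(OC)c1 | intermediate (not isolated)
16 | pentamer boronic acid (B(OH)2 in place of the bromine of 13) | OB(O)c1cc(OC)c(Oc2cc(OC)c(OC)c(OC)c2Oc2cc(OC)c(Oc3cc(OC)c(OC)c(OC)c3Oc3cc(OC)c(OC)c(OC)c3)c(OC)c2)c(OC)c1 | intermediate
17 | heptamer bromide: rings B to H joined as in the target (C4 of B, D, F to C1 of C, E, G; C6 of C, E, G to C1 of D, F, H), every hydroxyl as methyl ether, bromine at C1 of ring B | Brc1cc(OC)c(Oc2cc(OC)c(OC)c(OC)c2Oc2cc(OC)c(Oc3cc(OC)c(OC)c(OC)c3Oc3cc(OC)c(Oc4cc(OC)c(OC)c(OC)c4Oc4cc(OC)c(OC)c(OC)c4)c(OC)c3)c(OC)c2)c(OC)c1 | intermediate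
18 | heptamer phenol: as 17 with hydroxyl in place of bromine at C1 of ring B | Oc1cc(OC)c(Oc2cc(OC)c(OC)c(OC)c2Oc2cc(OC)c(Oc3cc(OC)c(OC)c(OC)c3Oc3cc(OC)c(Oc4cc(OC)c(OC)c(OC)c4Oc4cc(OC)c(OC)c(OC)c4)c(OC)c3)c(OC)c2)c(OC)c1 | intermediate
19 | methyl bromoacetate | COC(=O)CBr | starting material
20 | methyl 2-(heptamer-oxy)acetate (O-carboxymethyl ether of 18, methyl ester) | COC(=O)COc1cc(OC)c(Oc2cc(OC)c(OC)c(OC)c2Oc2cc(OC)c(Oc3cc(OC)c(OC)c(OC)c3Oc3cc(OC)c(Oc4cc(OC)c(OC)c(OC)c4Oc4cc(OC)c(OC)c(OC)c4)c(OC)c3)c(OC)c2)c(OC)c1 | intermediate
21 | methyl acetoacetate | COC(=O)CC(C)=O | starting material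
22 | methyl acetoacetate dianion (sodium lithium salt) | [Na+].[Li+].[CH2-]C(=O)[CH-]C(=O)OC | intermediate (not isolated)
23 | methyl 6-(heptamer-oxy)-3,5-dioxohexanoate | COC(=O)CC(=O)CC(=O)COc1cc(OC)c(Oc2cc(OC)c(OC)c(OC)c2Oc2cc(OC)c(Oc3cc(OC)c(OC)c(OC)c3Oc3cc(OC)c(Oc4cc(OC)c(OC)c(OC)c4Oc4cc(OC)c(OC)c(OC)c4)c(OC)c3)c(OC)c2)c(OC)c1 | intermediate
24 | 2-(heptamer-oxy)cyclohexane-1,3,5-trione (keto form of 25) | O=C1CC(=O)C(Oc2cc(OC)c(Oc3cc(OC)c(OC)c(OC)c3Oc3cc(OC)c(Oc4cc(OC)c(OC)c(OC)c4Oc4cc(OC)c(Oc5cc(OC)c(OC)c(OC)c5Oc5cc(OC)c(OC)c(OC)c5)c(OC)c4)c(OC)c3)c(OC)c2)C(=O)C1 | intermediate (not isolated)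
25 | octamer triol: ring A free 2,4,6-trihydroxyphenyl ether, rings B to H as methyl ethers | Oc1cc(O)c(Oc2cc(OC)c(Oc3cc(OC)c(OC)c(OC)c3Oc3cc(OC)c(Oc4cc(OC)c(OC)c(OC)c4Oc4cc(OC)c(Oc5cc(OC)c(OC)c(OC)c5Oc5cc(OC)c(OC)c(OC)c5)c(OC)c4)c(OC)c3)c(OC)c2)c(O)c1 | intermediate
26 | CNP0206369.0 | Oc1cc(O)c(Oc2cc(O)c(Oc3cc(O)c(O)c(O)c3Oc3cc(O)c(Oc4cc(O)c(O)c(O)c4Oc4cc(O)c(Oc5cc(O)c(O)c(O)c5Oc5cc(O)c(O)c(O)c5)c(O)c4)c(O)c3)c(O)c2)c(O)c1 | target

## Step count and least certain steps

Total: 13 steps. Longest linear sequence: 13 steps (1 to 26); block phenol 7, made in steps 1 to 3, enters three times (steps 4, 6 and 8).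

**Step 12 (key step).** Lactonisation through the C5 enol oxygen, or retro-Claisen cleavage of the diketone by methoxide, may outrun carbon acylation. The C6 carbanion is present only in low concentration, and in the fully enolised chain the ester is deactivated. Fallback: ring A is attached ready-made. Setting out from heptamer bromide 17, a copper-catalysed Ullmann coupling (CuI, picolinic acid, K3PO4, DMSO, 90 °C) with 2,4,6-trimethoxyphenol F1 would give the permethylated octamer F2. Here the crowded partner is the phenol and the bromide is unhindered, the polarity this coupling tolerates. Cleavage of all twenty-one methyl ethers of F2 with BBr3 returns to the route at 26.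

**Step 8.** The boronic acid 16 is the limiting and most valuable partner, and it may be lost by protodeboronation or oxidative hydroxylation before it couples. The electron-rich phenol 7 may also be oxidised by divalent copper and air. Fallback: setting out from pentamer bromide 13, halogen exchange (CuI, NaI, trans-N,N'-dimethylcyclohexane-1,2-diamine, dioxane, 110 °C) would give the pentamer iodide F3. An oxygen-free Ullmann coupling of F3 with 7 (CuI, picolinic acid, K3PO4, DMSO, 80 °C), in which the iodide should react well before the bromide of 7, rejoins the route at 17.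

**Step 6.** The same losses threaten on the trimer, to a smaller degree. Fallback: setting out from trimer bromide 9, the same halogen exchange would give the trimer iodide F4, and its oxygen-free Ullmann coupling with 7 under the conditions above rejoins the route at 13.

**Step 2.** Addition of a hindered phenoxide to a ring carrying three methoxy donors may be so slow that the forcing conditions degrade the aldehyde. Fallback: copper catalysis in place of addition–elimination. Rieche formylation (Cl2CHOMe, TiCl4, CH2Cl2, 0 °C) of commercial 5-bromo-1,2,3-trimethoxybenzene F5 would give 6-bromo-2,3,4-trimethoxybenzaldehyde F6, whose ortho-formyl bromide is activated towards copper. Its coupling with phenol 4 (CuI, picolinic acid, K3PO4, DMSO, 80 °C), whose own bromide lies para to the phenoxide oxygen and is deactivated, sets out from 4 and rejoins the route at 5.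

**Step 11.** Enolisation of the aryloxyacetate by the strongly basic dianion, or cleavage of the product by the methoxide set free, may compete with acylation. Fallback: setting out from phenol 18, alkylation with 2-chloro-N-methoxy-N-methylacetamide F7 (K2CO3, NaI, DMF, 60 °C) would give the Weinreb amide F8. Its adduct with dianion 22 is a stable chelate that releases the ketone only on work-up, so no alkoxide is formed in the flask, and the route is rejoined at 23.

**Step 13.** Ether cleavage may stop short at some of the eighteen sites as boron chelates precipitate, and the free polyphenol may be oxidised by air during isolation. Fallback: setting out from 25, the crude product of the BBr3 treatment is acetylated (Ac2O, pyridine) to the henicosaacetate F9, which is stable to air and separable on silica from incompletely demethylated material. Methanolysis (HCl, degassed MeOH) then gives 26.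

## Further compounds

F1 | step 12 | 2,4,6-trimethoxyphenol | COc1cc(OC)c(O)c(OC)c1
F2 | step 12 | permethylated octamer (ring A 2,4,6-trimethoxyphenyl ether, rings B to H as in 25) | COc1cc(OC)c(Oc2cc(OC)c(Oc3cc(OC)c(OC)c(OC)c3Oc3cc(OC)c(Oc4cc(OC)c(OC)c(OC)c4Oc4cc(OC)c(Oc5cc(OC)c(OC)c(OC)c5Oc5cc(OC)c(OC)c(OC)c5)c(OC)c4)c(OC)c3)c(OC)c2)c(OC)c1
F3 | step 8 | pentamer iodide (iodine in place of the bromine of 13) | Ic1cc(OC)c(Oc2cc(OC)c(OC)c(OC)c2Oc2cc(OC)c(Oc3cc(OC)c(OC)c(OC)c3Oc3cc(OC)c(OC)c(OC)c3)c(OC)c2)c(OC)c1
F4 | step 6 | trimer iodide (iodine in place of the bromine of 9) | Ic1cc(OC)c(Oc2cc(OC)c(OC)c(OC)c2Oc2cc(OC)c(OC)c(OC)c2)c(OC)c1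
F5 | step 2 | 5-bromo-1,2,3-trimethoxybenzene | COc1cc(Br)cc(OC)c1OC
F6 | step 2 | 6-bromo-2,3,4-trimethoxybenzaldehyde | COc1cc(Br)c(C=O)c(OC)c1OC
F7 | step 11 | 2-chloro-N-methoxy-N-methylacetamide | CON(C)C(=O)CCl
F8 | step 11 | N-methoxy-N-methyl-2-(heptamer-oxy)acetamide | CON(C)C(=O)COc1cc(OC)c(Oc2cc(OC)c(OC)c(OC)c2Oc2cc(OC)c(Oc3cc(OC)c(OC)c(OC)c3Oc3cc(OC)c(Oc4cc(OC)c(OC)c(OC)c4Oc4cc(OC)c(OC)c(OC)c4)c(OC)c3)c(OC)c2)c(OC)c1
F9 | step 13 | henicosaacetate of 26 | CC(=O)Oc1cc(OC(C)=O)c(Oc2cc(OC(C)=O)c(Oc3cc(OC(C)=O)c(OC(C)=O)c(OC(C)=O)c3Oc3cc(OC(C)=O)c(Oc4cc(OC(C)=O)c(OC(C)=O)c(OC(C)=O)c4Oc4cc(OC(C)=O)c(Oc5cc(OC(C)=O)c(OC(C)=O)c(OC(C)=O)c5Oc5cc(OC(C)=O)c(OC(C)=O)c(OC(C)=O)c5)c(OC(C)=O)c4)c(OC(C)=O)c3)c(OC(C)=O)c2)c(OC(C)=O)c1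
A1 | alternative 1 | permethylated octamer bound through ring G to cyclopentadienylruthenium hexafluorophosphate, drawn as its components | COc1cc(OC)c(Oc2cc(OC)c(Oc3cc(OC)c(OC)c(OC)c3Oc3cc(OC)c(Oc4cc(OC)c(OC)c(OC)c4Oc4cc(OC)c(Oc5cc(OC)c(OC)c(OC)c5Oc5cc(OC)c(OC)c(OC)c5)c(OC)c4)c(OC)c3)c(OC)c2)c(OC)c1.[cH-]1cccc1.[Ru+2].F[P-](F)(F)(F)(F)F
A2 | alternative 1 | cyclopentadienylruthenium complex of 1,2-dichloro-3,4,5-trimethoxybenzene, hexafluorophosphate, drawn as its components | COc1cc(Cl)c(Cl)c(OC)c1OC.[cH-]1cccc1.[Ru+2].F[P-](F)(F)(F)(F)F
A3 | alternative 1 | hexamer phenol (rings A to F as methyl ethers, hydroxyl at C4 of ring F) | COc1cc(OC)c(Oc2cc(OC)c(Oc3cc(OC)c(OC)c(OC)c3Oc3cc(OC)c(Oc4cc(OC)c(OC)c(OC)c4Oc4cc(OC)c(O)c(OC)c4)c(OC)c3)c(OC)c2)c(OC)c1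
A4 | alternative 1 | 3,4,5-trimethoxyphenol | COc1cc(O)cc(OC)c1OC
A5 | alternative 2 | ring A to E pentamer, ring E with free C3 hydroxyl and methoxymethyl ether at C6 | COCOc5c(OC)c(OC)c(O)cc5Oc4c(OC)cc(Oc3c(OC)c(OC)c(OC)cc3Oc2c(OC)cc(Oc1c(OC)cc(OC)cc1OC)cc2OC)cc4OC
A6 | alternative 2 | racemic 4-[1-(ring A to D tetramer-oxy)vinyl]-4-(methoxymethoxy)-2,3-dimethoxycyclobut-2-en-1-one | C=C(Oc4c(OC)cc(Oc3c(OC)c(OC)c(OC)cc3Oc2c(OC)cc(Oc1c(OC)cc(OC)cc1OC)cc2OC)cc4OC)C1(OCOC)C(OC)=C(OC)C1=O
A7 | alternative 3 | octamer tetraphenol, free hydroxyl at C4 of rings C, E, G and H | COc1cc(OC)c(Oc2cc(OC)c(Oc3cc(OC)c(O)c(OC)c3Oc3cc(OC)c(Oc4cc(OC)c(O)c(OC)c4Oc4cc(OC)c(Oc5cc(OC)c(O)c(OC)c5Oc5cc(OC)c(O)c(OC)c5)c(OC)c4)c(OC)c3)c(OC)c2)c(OC)c1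
A8 | alternative 3 | octamer tetra-aldehyde, formyl at C4 of rings C, E, G and H | COc1cc(OC)c(Oc2cc(OC)c(Oc3cc(OC)c(C=O)c(OC)c3Oc3cc(OC)c(Oc4cc(OC)c(C=O)c(OC)c4Oc4cc(OC)c(Oc5cc(OC)c(C=O)c(OC)c5Oc5cc(OC)c(C=O)c(OC)c5)c(OC)c4)c(OC)c3)c(OC)c2)c(OC)c1
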